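Assumption: ring atoms are referred to by p-menthane numbering (C1 bears the CH2OH carbon C7, C2 = C=O, C3 = O-epoxyacyl, C4 = i-Pr, C5 = O-angeloyl, C6 = =CH); read from the SMILES, the target is (3S,4R,5R) with a (Z)-angelate and a (2R,3R)-epoxyangelate.

**Retrosynthetic overview**
1. Target 19 ⇒ enone 18 by cutting C1–C7 (Morita–Baylis–Hillman with CH2O); 18 ⇒ core 9 + angelic acid 10 + epoxy acid 13 (two esterifications).
2. Core 9 ⇒ Z-enal/alkanal dialdehyde 8 by cutting the C2–C3 acyloin bond: a ring-closing NHC crossed benzoin in which C2 is the acyl anion (Breslow intermediate) and the C3 aldehyde the acceptor. This forms the only carbocycle and sets C3.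
3. 8 ⇒ alkynyl acetal 5 (Lindlar reduction, hydrolysis); 5 ⇒ isovaleraldehyde 4 + ynal 3 by a D-proline anti cross-aldol that sets C4 and C5; 3 ⇒ 3,3-diethoxypropyne 1.
4. Ring order: the cyclohexenone (step 6) and the side-chain oxirane (Sharpless epoxidation, step 8) are made independently and joined in step 10.

**Route**

Step 1
Reactants: 1 3,3-diethoxyprop-1-yne
Product: 3 4,4-diethoxybut-2-ynal, via lithium acetylide 2 (not isolated)
Conditions: n-BuLi, THF, −78 °C; DMF, −78 → 0 °C; AcOH quench, aqueous work-up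
Reagents that add atoms: N,N-dimethylformamide, CN(C)C=O
Why: Formylation of the lithium acetylide with DMF (Bouveault-type) gives a non-enolisable, strongly electrophilic aldol acceptor that carries C2 as an acetal.

Step 2
Reactants: 3 4,4-diethoxybut-2-ynal; 4 3-methylbutanal
Product: 5 (2R,3S)-6,6-diethoxy-3-hydroxy-2-(propan-2-yl)hex-4-ynal
Conditions: D-proline (20 mol%), DMF, 4 °C, slow addition of 4 (syringe pump)
Reagents that add atoms: none
Why: Proline-catalysed direct cross-aldol: the (E)-enamine of the only enolisable partner adds to the ynal through the acid-organised Houk–List transition state, which with D-proline gives the anti adduct and so sets C4 (R) and C5 with the cis ring relationship of i-Pr and O5.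

Step 3
Reactants: 5 (2R,3S)-6,6-diethoxy-3-hydroxy-2-(propan-2-yl)hex-4-ynal
Product: 6 (2R,3S)-3-[(tert-butyldimethylsilyl)oxy]-6,6-diethoxy-2-(propan-2-yl)hex-4-ynal
Conditions: TBSCl, imidazole, DMF, 0 °C → rt
Reagents that add atoms: tert-butyldimethylsilyl chloride, CC(C)(C)[Si](C)(C)Cl
Why: Silyl ether formation under mild conditions blocks retro-aldol and later lactol formation, and avoids the acetal activation that silyl triflates can cause; no stereocentre is touched.

Step 4
Reactants: 6 (2R,3S)-3-[(tert-butyldimethylsilyl)oxy]-6,6-diethoxy-2-(propan-2-yl)hex-4-ynal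
Product: 7 (2R,3R,4Z)-3-[(tert-butyldimethylsilyl)oxy]-6,6-diethoxy-2-(propan-2-yl)hex-4-enal
Conditions: H2 (1 atm), Lindlar catalyst, quinoline, EtOAc, rt
Reagents that add atoms: none
Why: Lindlar semi-hydrogenation adds H2 syn on poisoned Pd and gives the Z-alkene that places C2 and C5 cis, as ring closure requires; aldehyde, acetal and silyl ether are inert.

Step 5
Reactants: 7 (2R,3R,4Z)-3-[(tert-butyldimethylsilyl)oxy]-6,6-diethoxy-2-(propan-2-yl)hex-4-enal
Product: 8 (2Z,4R,5R)-4-[(tert-butyldimethylsilyl)oxy]-5-(propan-2-yl)hex-2-enedial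
Conditions: 10% aq. oxalic acid on SiO2, CH2Cl2, 0 °C → rt; used crude at once
Reagents that add atoms: water, O
Why: Mild acid hydrolysis of the easily ionised allylic acetal (oxocarbenium pathway) unveils the Z-enal while the secondary TBS ether survives and the short contact time limits Z→E isomerisation.

Step 6
Reactants: 8 (2Z,4R,5R)-4-[(tert-butyldimethylsilyl)oxy]-5-(propan-2-yl)hex-2-enedial
Product: 9 (4R,5S,6S)-4-[(tert-butyldimethylsilyl)oxy]-6-hydroxy-5-(propan-2-yl)cyclohex-2-en-1-one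
Conditions: 2-(pentafluorophenyl)-6,7-dihydro-5H-pyrrolo[2,1-c][1,2,4]triazolium BF4 (20 mol%), i-Pr2NEt (20 mol%), CH2Cl2 (0.02 M), rt, Ar
Reagents that add atoms: none
Why: Proposed new method: the electron-poor triazolylidene adds to the unhindered enal carbonyl (C2) and the resulting Breslow intermediate attacks the hindered C3 aldehyde through a chair-like six-membered transition state (i-Pr equatorial, new OH equatorial and trans to it, β-attack would need a four-membered ring), and because the benzoin is reversible the conjugated acyloin with 3,4-trans/4,5-cis substituents is also the thermodynamic product; the closest known reactions are NHC-catalysed intramolecular crossed aldehyde–aldehyde benzoin cyclisations of sugar-derived dialdehydes to inososes and the acyl-anion (Stetter, aza-benzoin) reactions of enals with N-C6F5 triazolium catalysts.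

Step 7
Reactants: 10 (2Z)-2-methylbut-2-enoic acid
Product: 11 (2Z)-2-methylbut-2-en-1-ol
Conditions: LiAlH4, Et2O, 0 °C → rt; aqueous work-up
Reagents that add atoms: none
Why: Hydride reduction of the carboxylic acid to the allylic alcohol proceeds by 1,2-reduction and retains the Z geometry.

Step 8
Reactants: 11 (2Z)-2-methylbut-2-en-1-ol
Product: 12 [(2S,3R)-2,3-dimethyloxiran-2-yl]methanol
Conditions: Ti(Oi-Pr)4 (10 mol%), L-(+)-diethyl tartrate (12 mol%), t-BuOOH, 4 Å MS, CH2Cl2, −20 °C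
Reagents that add atoms: tert-butyl hydroperoxide, CC(C)(C)OO
Why: Sharpless asymmetric epoxidation: the Ti–L-tartrate complex delivers oxygen to the enantioface that gives the (2S,3R) epoxy alcohol, and the stereospecific syn transfer keeps the two methyl groups trans.

Step 9
Reactants: 12 [(2S,3R)-2,3-dimethyloxiran-2-yl]methanol
Product: 13 (2R,3R)-2,3-dimethyloxirane-2-carboxylic acid
Conditions: TEMPO (cat.), PhI(OAc)2 (2.2 equiv), MeCN/H2O 1:1, 0 °C → rt
Reagents that add atoms: water, O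
Why: Oxoammonium (TEMPO/BAIB) oxidation via the aldehyde hydrate gives the acid under near-neutral conditions without touching the epoxide; the 2S→2R change is only a CIP priority change.

Step 10
Reactants: 9 (4R,5S,6S)-4-[(tert-butyldimethylsilyl)oxy]-6-hydroxy-5-(propan-2-yl)cyclohex-2-en-1-one; 13 (2R,3R)-2,3-dimethyloxirane-2-carboxylic acid
Product: 15 (1S,5R,6S)-5-[(tert-butyldimethylsilyl)oxy]-2-oxo-6-(propan-2-yl)cyclohex-3-en-1-yl (2R,3R)-2,3-dimethyloxirane-2-carboxylate, via mixed anhydride 14 (not isolated)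
Conditions: 13, 2,4,6-Cl3C6H2COCl, Et3N, THF, 0 °C → rt; then 9, DMAP, toluene, rt
Reagents that add atoms: none
Why: Yamaguchi esterification: the shielded trichlorobenzoyl carbonyl steers DMAP and then the C3 α-ketol hydroxyl to the epoxy-acyl carbonyl; the acid has no α-hydrogen to epimerise and C3 stays in its preferred configuration.

Step 11
Reactants: 15 (1S,5R,6S)-5-[(tert-butyldimethylsilyl)oxy]-2-oxo-6-(propan-2-yl)cyclohex-3-en-1-yl (2R,3R)-2,3-dimethyloxirane-2-carboxylate
Product: 16 (1S,5R,6R)-5-hydroxy-2-oxo-6-(propan-2-yl)cyclohex-3-en-1-yl (2R,3R)-2,3-dimethyloxirane-2-carboxylate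
Conditions: HF·pyridine, pyridine, THF, 0 °C → rt
Reagents that add atoms: none
Why: Fluoride-driven Si–O cleavage under buffered conditions frees the allylic C5–OH; O3 and O5 are trans, so 1,3-acyl migration is disfavoured.

Step 12
Reactants: 16 (1S,5R,6R)-5-hydroxy-2-oxo-6-(propan-2-yl)cyclohex-3-en-1-yl (2R,3R)-2,3-dimethyloxirane-2-carboxylate; 10 (2Z)-2-methylbut-2-enoic acid
Product: 18 (1S,5R,6R)-5-{[(2Z)-2-methylbut-2-enoyl]oxy}-2-oxo-6-(propan-2-yl)cyclohex-3-en-1-yl (2R,3R)-2,3-dimethyloxirane-2-carboxylate, via angelic mixed anhydride 17 (not isolated)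
Conditions: 10, 2,4,6-Cl3C6H2COCl, Et3N (2.5 equiv), toluene, rt; then 16, 80 °C (no DMAP)
Reagents that add atoms: none
Why: Acylation with the angelic 2,4,6-trichlorobenzoic mixed anhydride without a nucleophilic catalyst is a stereoconservative angeloylation (no acylpyridinium, so no Z→E drift to the tiglate), and O-acylation leaves C5 unchanged.

Step 13
Reactants: 18 (1S,5R,6R)-5-{[(2Z)-2-methylbut-2-enoyl]oxy}-2-oxo-6-(propan-2-yl)cyclohex-3-en-1-yl (2R,3R)-2,3-dimethyloxirane-2-carboxylate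
Product: 19 (1S,5R,6R)-3-(hydroxymethyl)-5-{[(2Z)-2-methylbut-2-enoyl]oxy}-2-oxo-6-(propan-2-yl)cyclohex-3-en-1-yl (2R,3R)-2,3-dimethyloxirane-2-carboxylate
Conditions: 37% aq. HCHO, DMAP (0.3 equiv), THF, rt
Reagents that add atoms: formaldehyde, C=O
Why: Morita–Baylis–Hillman reaction: reversible conjugate addition of DMAP gives an enolate that adds to formaldehyde at C1, and E1cB loss of DMAP restores the enone; no stereocentre is involved.

**Compound list**
1 | 3,3-diethoxyprop-1-yne | C#CC(OCC)OCC | starting material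
2 | lithium 3,3-diethoxyprop-1-yn-1-ide | [Li]C#CC(OCC)OCC | intermediate (not isolated)
3 | 4,4-diethoxybut-2-ynal | O=CC#CC(OCC)OCC | intermediate
4 | 3-methylbutanal (isovaleraldehyde) | CC(C)CC=O | starting material
5 | (2R,3S)-6,6-diethoxy-3-hydroxy-2-(propan-2-yl)hex-4-ynal | O=C[C@H](C(C)C)[C@H](O)C#CC(OCC)OCC | intermediate
6 | (2R,3S)-3-[(tert-butyldimethylsilyl)oxy]-6,6-diethoxy-2-(propan-2-yl)hex-4-ynal | O=C[C@H](C(C)C)[C@H](O[Si](C)(C)C(C)(C)C)C#CC(OCC)OCC | intermediate
7 | (2R,3R,4Z)-3-[(tert-butyldimethylsilyl)oxy]-6,6-diethoxy-2-(propan-2-yl)hex-4-enal | O=C[C@H](C(C)C)[C@H](O[Si](C)(C)C(C)(C)C)/C=C\C(OCC)OCC | intermediate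
8 | (2Z,4R,5R)-4-[(tert-butyldimethylsilyl)oxy]-5-(propan-2-yl)hex-2-enedial | O=C[C@H](C(C)C)[C@H](O[Si](C)(C)C(C)(C)C)/C=C\C=O | intermediate
9 | (4R,5S,6S)-4-[(tert-butyldimethylsilyl)oxy]-6-hydroxy-5-(propan-2-yl)cyclohex-2-en-1-one | CC(C)(C)[Si](C)(C)O[C@@H]1C=CC(=O)[C@@H](O)[C@@H]1C(C)C | intermediate
10 | (2Z)-2-methylbut-2-enoic acid (angelic acid) | C/C=C(/C)C(=O)O | starting material
11 | (2Z)-2-methylbut-2-en-1-ol | C/C=C(/C)CO | intermediate
12 | [(2S,3R)-2,3-dimethyloxiran-2-yl]methanol | OC[C@]1(C)O[C@@H]1C | intermediate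
13 | (2R,3R)-2,3-dimethyloxirane-2-carboxylic acid | OC(=O)[C@]1(C)O[C@@H]1C | intermediate
14 | (2R,3R)-2,3-dimethyloxirane-2-carboxylic 2,4,6-trichlorobenzoic anhydride | O=C(OC(=O)[C@]1(C)O[C@@H]1C)c1c(Cl)cc(Cl)cc1Cl | intermediate (not isolated)
15 | (1S,5R,6S)-5-[(tert-butyldimethylsilyl)oxy]-2-oxo-6-(propan-2-yl)cyclohex-3-en-1-yl (2R,3R)-2,3-dimethyloxirane-2-carboxylate | CC(C)(C)[Si](C)(C)O[C@@H]1C=CC(=O)[C@@H](OC(=O)[C@]2(C)O[C@@H]2C)[C@@H]1C(C)C | intermediate
16 | (1S,5R,6R)-5-hydroxy-2-oxo-6-(propan-2-yl)cyclohex-3-en-1-yl (2R,3R)-2,3-dimethyloxirane-2-carboxylate | O[C@@H]1C=CC(=O)[C@@H](OC(=O)[C@]2(C)O[C@@H]2C)[C@@H]1C(C)C | intermediate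
17 | (2Z)-2-methylbut-2-enoic 2,4,6-trichlorobenzoic anhydride | C/C=C(/C)C(=O)OC(=O)c1c(Cl)cc(Cl)cc1Cl | intermediate (not isolated)
18 | (1S,5R,6R)-5-{[(2Z)-2-methylbut-2-enoyl]oxy}-2-oxo-6-(propan-2-yl)cyclohex-3-en-1-yl (2R,3R)-2,3-dimethyloxirane-2-carboxylate | C/C=C(/C)C(=O)O[C@@H]1C=CC(=O)[C@@H](OC(=O)[C@]2(C)O[C@@H]2C)[C@@H]1C(C)C | intermediate
19 | (1S,5R,6R)-3-(hydroxymethyl)-5-{[(2Z)-2-methylbut-2-enoyl]oxy}-2-oxo-6-(propan-2-yl)cyclohex-3-en-1-yl (2R,3R)-2,3-dimethyloxirane-2-carboxylate (CNP0293054.1) | C/C=C(/C)C(=O)O[C@@H]1C=C(CO)C(=O)[C@@H](OC(=O)[C@]2(C)O[C@@H]2C)[C@@H]1C(C)C | target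

**Step count**
Total: 13 steps. Longest linear sequence: 10 steps (steps 1–6 and 10–13, from 1); the side-chain branch (steps 7–9) joins at step 10.

**Three steps most likely to fail, with fallbacks**

Step 6 (ring-closing benzoin). The enal-derived Breslow intermediate may leak into homoenolate or redox channels, or 8 may have partly isomerised to the E-enal, which cannot cyclise. The fallback sets out from 8 and comes back at 9. The enal is masked by conjugate addition of thiophenol (PhSH, cat. Et3N, CH2Cl2, 0 °C), which works on either alkene geometry and gives (2R,3S)-3-[(tert-butyldimethylsilyl)oxy]-4-(phenylsulfanyl)-2-(propan-2-yl)hexanedial F3 as a mixture at the sulfur-bearing carbon. Its unhindered saturated aldehyde is an ordinary benzoin donor, so thiazolium or triazolium catalysis closes the ring to 4-[(tert-butyldimethylsilyl)oxy]-2-hydroxy-5-(phenylsulfanyl)-3-(propan-2-yl)cyclohexan-1-one F4. Oxidation with mCPBA (1 equiv, −78 °C) gives the sulfoxide 5-(benzenesulfinyl)-4-[(tert-butyldimethylsilyl)oxy]-2-hydroxy-3-(propan-2-yl)cyclohexan-1-one F5, and thermal syn-elimination toward the acidic C1–H (toluene, 80 °C) restores the enone of 9.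

Step 2 (cross-aldol). Isovaleraldehyde is a sluggish donor, and proline may add to the ynal in aza-Michael fashion. The fallback sets out from 3 and comes back at 6. Anti-selective allylboration of 3 with (E)-(4-methylpent-2-en-1-yl)diisopinocampheylborane (from trans-4-methylpent-2-ene, n-BuLi/KOt-Bu, then (−)-Ipc2BOMe and BF3·OEt2; −78 °C; NaOH/H2O2) gives (3S,4S)-7,7-diethoxy-3-(propan-2-yl)hept-1-en-5-yn-4-ol F1. The choice of the (−)-Ipc2BOMe-derived reagent rests on recalled Brown selectivities and should be checked against the literature before use. Silylation (TBSCl, imidazole, DMF) gives tert-butyl{[(3S,4S)-7,7-diethoxy-3-(propan-2-yl)hept-1-en-5-yn-4-yl]oxy}dimethylsilane F2. Selective ozonolysis of the terminal alkene in the presence of the alkyne (O3, CH2Cl2/MeOH, −78 °C, Sudan III end-point; Me2S) unveils the C3 aldehyde and gives 6.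

Step 13 (late Morita–Baylis–Hillman). The aqueous amine conditions may cleave the activated α-acyloxy ketone ester or simply be too slow on this hindered enone. The fallback sets out from 18 and comes back at 19. Johnson α-iodination (I2, pyridine, CH2Cl2, 0 °C → rt) gives (1S,5S,6R)-3-iodo-5-{[(2Z)-2-methylbut-2-enoyl]oxy}-2-oxo-6-(propan-2-yl)cyclohex-3-en-1-yl (2R,3R)-2,3-dimethyloxirane-2-carboxylate F6. Stille coupling with (tributylstannyl)methanol (Pd2(dba)3, AsPh3, CuI, NMP, 50 °C) then installs the CH2OH group and gives 19.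

**Further compounds**
F1 | step 2 | (3S,4S)-7,7-diethoxy-3-(propan-2-yl)hept-1-en-5-yn-4-ol | C=C[C@H](C(C)C)[C@H](O)C#CC(OCC)OCC
F2 | step 2 | tert-butyl{[(3S,4S)-7,7-diethoxy-3-(propan-2-yl)hept-1-en-5-yn-4-yl]oxy}dimethylsilane | C=C[C@H](C(C)C)[C@H](O[Si](C)(C)C(C)(C)C)C#CC(OCC)OCC
F3 | step 6 | (2R,3S)-3-[(tert-butyldimethylsilyl)oxy]-4-(phenylsulfanyl)-2-(propan-2-yl)hexanedial (C4 epimers) | O=C[C@H](C(C)C)[C@H](O[Si](C)(C)C(C)(C)C)C(Sc1ccccc1)CC=O
F4 | step 6 | 4-[(tert-butyldimethylsilyl)oxy]-2-hydroxy-5-(phenylsulfanyl)-3-(propan-2-yl)cyclohexan-1-one (C2, C3, C4 configured as in 9; C5 epimers) | CC(C)(C)[Si](C)(C)O[C@@H]1C(Sc2ccccc2)CC(=O)[C@@H](O)[C@@H]1C(C)C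
F5 | step 6 | 5-(benzenesulfinyl)-4-[(tert-butyldimethylsilyl)oxy]-2-hydroxy-3-(propan-2-yl)cyclohexan-1-one (C2, C3, C4 configured as in 9) | CC(C)(C)[Si](C)(C)O[C@@H]1C(S(=O)c2ccccc2)CC(=O)[C@@H](O)[C@@H]1C(C)C
F6 | step 13 | (1S,5S,6R)-3-iodo-5-{[(2Z)-2-methylbut-2-enoyl]oxy}-2-oxo-6-(propan-2-yl)cyclohex-3-en-1-yl (2R,3R)-2,3-dimethyloxirane-2-carboxylate | C/C=C(/C)C(=O)O[C@@H]1C=C(I)C(=O)[C@@H](OC(=O)[C@]2(C)O[C@@H]2C)[C@@H]1C(C)C
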